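**Retrosynthetic overview**

- The strategy rests on the central aryl ester: its C(=O)–O bond joins O-4 of ring A to a benzoyl carbon flanked in ring B by a heptyl group (C-2′) and a methoxy group (C-6′), and ring B has the 4′,6′-dioxygen-2′-alkyl benzoate pattern of a cyclized 3,5,7-trioxo acid chain.
- Ring B is opened across C1′–C2′ (chain C2–C7) to an aryl 3,5,7-trioxotetradecanoate, and the ester C–O bond is then cut to a diketo-acylketene plus the ring A 4-phenol. The hindered ester is thus made from an unhindered ketene and ring B is closed on it afterwards.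
- Ring A comes from the same diketo-dioxinone by base-mediated aldol aromatization with the dioxinone acetal left in place. The acetonide masks the ortho oxygen while the only free phenol is allylated; benzyl alkoxide then opens the acetonide to the benzyl ester, the released ortho phenol is methylated and the allyl group is removed.
- The diketo-dioxinone is assembled from 2,2,6-trimethyl-4H-1,3-dioxin-4-one, acetyl chloride and octanoyl chloride by two Claisen-type acylations.
- Ring order: ring A first (step 4), ring B last (step 9), then double O-methylation and hydrogenolysis of the benzyl ester.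

Key step: step 9

Remark: locants follow benzoate numbering (C-1 bears the carboxyl carbon, primed locants for ring B), and chain locants C-1 to C-7 count from the ester carbonyl of the trioxo ester. Polycarbonyl compounds are drawn as keto tautomers although they will be largely enolized. The target has no stereogenic element.

**Route**

Step 1
Reactants: 1 2,2,6-trimethyl-4H-1,3-dioxin-4-one, 2 acetyl chloride
Product: 3 2,2-dimethyl-6-(2-oxopropyl)-4H-1,3-dioxin-4-one
Conditions: 1 (2 equiv), LiN(SiMe3)2 (2 equiv), THF, −78 °C; then 2 (1 equiv), −78 °C; 1 M HCl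
Reagents that add atoms: none
Why: Deprotonation of the 6-methyl group gives the vinylogous lithium enolate of 1, which should be C-acylated at its terminal carbon by 2 in a crossed Claisen-type acylation, the second equivalent of enolate taking up the acidic proton of the product.

Step 2
Reactants: 4 octanoyl chloride
Product: 5 N-methoxy-N-methyloctanamide
Conditions: MeNH(OMe)·HCl, Et3N, CH2Cl2, 0 °C to rt
Reagents that add atoms: N,O-dimethylhydroxylamine hydrochloride, CNOC.Cl
Why: N-acylation of the hydroxylamine by the acid chloride gives the Weinreb amide, whose chelated tetrahedral adduct will stop the next acylation at the ketone stage.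

Step 3
Reactants: 3 2,2-dimethyl-6-(2-oxopropyl)-4H-1,3-dioxin-4-one, 5 N-methoxy-N-methyloctanamide
Product: 6 6-(2,4-dioxoundecyl)-2,2-dimethyl-4H-1,3-dioxin-4-one
Conditions: LiN(iPr)2 (2.2 equiv), THF, −78 °C; then 5, −78 to −40 °C; 1 M HCl (run on a scale that serves steps 4 and 9)
Reagents that add atoms: none
Why: Double deprotonation of 3 gives a dianion whose last-formed terminal carbanion should attack the Weinreb amide in a Claisen-type acylation, and the stable N-methoxy-N-methyl adduct prevents over-addition until the acidic quench.

Step 4
Reactants: 6 6-(2,4-dioxoundecyl)-2,2-dimethyl-4H-1,3-dioxin-4-one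
Product: 8 5-heptyl-7-hydroxy-2,2-dimethyl-4H-1,3-benzodioxin-4-one, via bicyclic aldol adduct 7 (not isolated)
Conditions: Et3N (3 equiv), CH2Cl2, rt; then TFA, 0 °C to rt
Reagents that add atoms: none
Why: Triethylamine should form the extended enolate of the dioxinone, whose C-5 adds to the heptyl-bearing ketone of the side chain in a 6-exo-trig intramolecular aldol reaction, and acid-promoted loss of water from adduct 7 with enolization of the remaining ring ketone should give the acetonide-protected resorcylate (base-mediated cycloaromatization of a diketo-dioxinone), the acetal staying intact because no ketene is released at room temperature.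

Step 5
Reactants: 8 5-heptyl-7-hydroxy-2,2-dimethyl-4H-1,3-benzodioxin-4-one
Product: 9 7-(allyloxy)-5-heptyl-2,2-dimethyl-4H-1,3-benzodioxin-4-one
Conditions: allyl bromide (1.2 equiv), K2CO3, acetone, 50 °C
Reagents that add atoms: allyl bromide, C=CCBr
Why: Williamson etherification can only take place at the 7-OH, because the second ring oxygen is locked in the acetonide, so the two oxygens of ring A are told apart without relying on any difference in phenol reactivity.

Step 6
Reactants: 9 7-(allyloxy)-5-heptyl-2,2-dimethyl-4H-1,3-benzodioxin-4-one, 10 benzyl alcohol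
Product: 11 benzyl 4-(allyloxy)-2-heptyl-6-hydroxybenzoate
Conditions: 10 (1.5 equiv), NaH (1.2 equiv), THF, 0 °C to rt; 1 M HCl
Reagents that add atoms: none
Why: Sodium benzyl oxide should add to the acyl carbon of the benzodioxinone and expel the hemiketal phenoxide, which loses acetone (alkoxide opening of a salicylate acetonide by addition–elimination), and the resulting ortho-phenoxide deactivates the new benzyl ester towards further attack.

Step 7
Reactants: 11 benzyl 4-(allyloxy)-2-heptyl-6-hydroxybenzoate
Product: 12 benzyl 4-(allyloxy)-2-heptyl-6-methoxybenzoate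
Conditions: MeI, K2CO3, DMF, 50 °C
Reagents that add atoms: iodomethane, CI
Why: Williamson methylation in a dipolar aprotic solvent with gentle heating should overcome the hydrogen bond of the 6-OH to the ester carbonyl, while the hindered benzyl ester and the allyl ether are inert to K2CO3 and MeI.

Step 8
Reactants: 12 benzyl 4-(allyloxy)-2-heptyl-6-methoxybenzoate
Product: 13 benzyl 2-heptyl-4-hydroxy-6-methoxybenzoate
Conditions: Pd(PPh3)4 (5 mol %), morpholine, THF, rt
Reagents that add atoms: none
Why: In this Tsuji–Trost deallylation zerovalent palladium ionizes the allyl aryl ether to a π-allyl complex that morpholine intercepts, freeing the 4-phenol while the benzyl ester and the methyl ether are untouched.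

Step 9
Reactants: 6 6-(2,4-dioxoundecyl)-2,2-dimethyl-4H-1,3-dioxin-4-one (second portion), 13 benzyl 2-heptyl-4-hydroxy-6-methoxybenzoate
Product: 17 benzyl 4-[(2-heptyl-4,6-dihydroxybenzoyl)oxy]-2-heptyl-6-methoxybenzoate, via acylketene 14 (not isolated), via triketo aryl ester 15 (not isolated), via ring B aldol adduct 16 (not isolated)
Conditions: 13 (concentrated in PhMe), 6 (1.5 equiv, added in portions), 110 °C; then Et3N, CH2Cl2, 0 °C to rt; then TFA, rt
Reagents that add atoms: none
Why: Proposed new method: thermolysis of 6 should release acetone by a retro-hetero-Diels–Alder reaction, and the 4-OH of 13, the only nucleophile present, should add to the unhindered sp carbon of acylketene 14 to give the triketo aryl ester 15, so that the depside C(=O)–O bond exists before its acyl carbon has any ortho neighbour. Triethylamine should then bring the C-2 methylene of 15 onto the C-7 ketone in a 6-exo-trig aldol closure (6-enolendo through the C2=C3 enolate or 6-enolexo through the ester enolate, both favoured) that makes the C2–C7 bond and the six-membered carbocycle of adduct 16, and trifluoroacetic acid should dehydrate 16 so that enolization of the C-3 and C-5 carbonyls gives aromatic ring B. The closest known reaction types are the capture of diketo-acylketenes by aliphatic alcohols followed by the same aldol aromatization to alkyl resorcylates and the acetoacetylation of phenols with 1; new is the aryl ester that must survive the ring closure. The two stereocenters of 16 are transient and become sp2 ring carbons, so no stereocenter remains to be controlled. The step needs O-acylation of the phenol to outrun collapse of 14 to its own 4-hydroxy-2-pyrone, which a concentrated solution of 13 and portionwise addition of 6 should favour, and it needs C2-to-C7 aldol closure in preference to lactonization or C6-to-C1 Claisen closure with loss of the ring A aryloxide, which the more electrophilic C-7 ketone, the aryl-ester-acidified C-2 position and a non-nucleophilic amine in an alcohol-free aprotic medium should favour. The positions of the two hydroxyls and the heptyl group on ring B follow from the 1,3,5,7 spacing of the carbonyl groups and need no control.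

Step 10
Reactants: 17 benzyl 4-[(2-heptyl-4,6-dihydroxybenzoyl)oxy]-2-heptyl-6-methoxybenzoate
Product: 18 benzyl 4-[(2-heptyl-4,6-dimethoxybenzoyl)oxy]-2-heptyl-6-methoxybenzoate
Conditions: MeI (excess), K2CO3, dry acetone, 50 °C
Reagents that add atoms: iodomethane, CI
Why: Williamson methylation should cap both ring B phenols, since the depside carbonyl is shielded by its two ortho substituents, the dry medium holds no nucleophile able to cleave it, and each phenoxide is trapped by MeI as it forms.

Step 11
Reactants: 18 benzyl 4-[(2-heptyl-4,6-dimethoxybenzoyl)oxy]-2-heptyl-6-methoxybenzoate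
Product: 19 4-[(2-heptyl-4,6-dimethoxybenzoyl)oxy]-2-heptyl-6-methoxybenzoic acid (CNP0300299.0)
Conditions: H2 (1 atm), 10% Pd/C, EtOAc, rt
Reagents that add atoms: none
Why: Catalytic hydrogenolysis should cleave only the benzylic C–O bond of the benzyl ester, because the aryl ester, the aryl methyl ethers and the alkyl chains are not reduced under these conditions.

**Compound list**

1 | 2,2,6-trimethyl-4H-1,3-dioxin-4-one | CC1=CC(=O)OC(C)(C)O1 | starting material
2 | acetyl chloride | CC(Cl)=O | starting material
3 | 2,2-dimethyl-6-(2-oxopropyl)-4H-1,3-dioxin-4-one | CC(=O)CC1=CC(=O)OC(C)(C)O1 | intermediate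
4 | octanoyl chloride | CCCCCCCC(Cl)=O | starting material
5 | N-methoxy-N-methyloctanamide | CCCCCCCC(=O)N(C)OC | intermediate
6 | 6-(2,4-dioxoundecyl)-2,2-dimethyl-4H-1,3-dioxin-4-one | CCCCCCCC(=O)CC(=O)CC1=CC(=O)OC(C)(C)O1 | intermediate
7 | 5-heptyl-5-hydroxy-2,2-dimethyl-4a,5-dihydro-4H-1,3-benzodioxine-4,7(6H)-dione (bicyclic aldol adduct, mixture of diastereomers, not isolated) | CCCCCCCC1(O)CC(=O)C=C2OC(C)(C)OC(=O)C12 | intermediate
8 | 5-heptyl-7-hydroxy-2,2-dimethyl-4H-1,3-benzodioxin-4-one | CCCCCCCc1cc(O)cc2OC(C)(C)OC(=O)c12 | intermediate
9 | 7-(allyloxy)-5-heptyl-2,2-dimethyl-4H-1,3-benzodioxin-4-one | CCCCCCCc1cc(OCC=C)cc2OC(C)(C)OC(=O)c12 | intermediate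
10 | benzyl alcohol | OCc1ccccc1 | starting material
11 | benzyl 4-(allyloxy)-2-heptyl-6-hydroxybenzoate | CCCCCCCc1cc(OCC=C)cc(O)c1C(=O)OCc1ccccc1 | intermediate
12 | benzyl 4-(allyloxy)-2-heptyl-6-methoxybenzoate | CCCCCCCc1cc(OCC=C)cc(OC)c1C(=O)OCc1ccccc1 | intermediate
13 | benzyl 2-heptyl-4-hydroxy-6-methoxybenzoate | CCCCCCCc1cc(O)cc(OC)c1C(=O)OCc1ccccc1 | intermediate
14 | 3,5,7-trioxotetradec-1-en-1-one (acylketene, not isolated) | CCCCCCCC(=O)CC(=O)CC(=O)C=C=O | intermediate
15 | 4-[(benzyloxy)carbonyl]-3-heptyl-5-methoxyphenyl 3,5,7-trioxotetradecanoate (not isolated) | CCCCCCCC(=O)CC(=O)CC(=O)CC(=O)Oc1cc(CCCCCCC)c(C(=O)OCc2ccccc2)c(OC)c1 | intermediate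
16 | 4-[(benzyloxy)carbonyl]-3-heptyl-5-methoxyphenyl 2-heptyl-2-hydroxy-4,6-dioxocyclohexane-1-carboxylate (ring B aldol adduct, mixture of diastereomers, not isolated) | CCCCCCCC1(O)CC(=O)CC(=O)C1C(=O)Oc1cc(CCCCCCC)c(C(=O)OCc2ccccc2)c(OC)c1 | intermediate
17 | benzyl 4-[(2-heptyl-4,6-dihydroxybenzoyl)oxy]-2-heptyl-6-methoxybenzoate | CCCCCCCc1cc(O)cc(O)c1C(=O)Oc1cc(CCCCCCC)c(C(=O)OCc2ccccc2)c(OC)c1 | intermediate
18 | benzyl 4-[(2-heptyl-4,6-dimethoxybenzoyl)oxy]-2-heptyl-6-methoxybenzoate | CCCCCCCc1cc(OC)cc(OC)c1C(=O)Oc1cc(CCCCCCC)c(C(=O)OCc2ccccc2)c(OC)c1 | intermediate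
19 | 4-[(2-heptyl-4,6-dimethoxybenzoyl)oxy]-2-heptyl-6-methoxybenzoic acid (CNP0300299.0) | CCCCCCCc1cc(OC(=O)c2c(CCCCCCC)cc(OC)cc2OC)cc(OC)c1C(=O)O | target

**Step count**

Total steps: 11. Longest linear sequence: 10 steps (steps 1, 3, 4, 5, 6, 7, 8, 9, 10, 11); step 2 is a one-step side branch, and compound 6 is used in steps 4 and 9.

**Steps most likely to fail**

1. Step 9. Capture of the acylketene by the electron-poor phenol may be slower than its intramolecular collapse to a pyrone. After capture, the aryl ester may be lost during the base treatment by lactonization or Claisen closure with expulsion of the aryloxide. The fallback is a conventional depside esterification with known chemistry; it sets out from 13 and comes back at 18, so it also passes by step 10. One portion of 13 is methylated at its free phenol (MeI, K2CO3, DMF, 50 °C) to benzyl 2-heptyl-4,6-dimethoxybenzoate F1, and hydrogenolysis (H2, 10% Pd/C, EtOAc) gives 2-heptyl-4,6-dimethoxybenzoic acid F2. Trifluoroacetic anhydride in toluene at rt converts F2 in the flask into 2-heptyl-4,6-dimethoxybenzoic trifluoroacetic anhydride F3. This electron-rich, doubly ortho-substituted mixed anhydride reacts through its acylium ion and should acylate the 4-OH of a second portion of 13 in spite of the hindrance, giving 18.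

2. Step 3. The dianion may be quenched by proton transfer or acylated at its internal carbon, and the enolizable product may condense further, so that conversion to 6 stays low. The fallback builds 6 by C-acylation of a malonate-type carbon and decarboxylation; it sets out from 1 and 4 and comes back at 6. The lithium enolate of 1 (LiN(SiMe3)2, THF, −78 °C) is acylated with the acid chloride of mono-allyl malonate to give allyl 4-(2,2-dimethyl-4-oxo-4H-1,3-dioxin-6-yl)-3-oxobutanoate F4. Its doubly activated methylene is C-acylated with 4 (MgCl2, pyridine, CH2Cl2, 0 °C) to give allyl 2-[(2,2-dimethyl-4-oxo-4H-1,3-dioxin-6-yl)acetyl]-3-oxodecanoate F5. Pd(PPh3)4 and morpholine in THF then remove the allyl group and the carboxyl carbon (deallylation and decarboxylation) to give 6.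

3. Step 4. Aldol closure through C-5 of the dioxinone may be slower than intermolecular condensation of the polycarbonyl chain, or the aldol adduct may dehydrate incompletely, so that conversion to the benzodioxinone stays low. The fallback forms the ester before the arene by ketene capture with an aliphatic alcohol and relies on the hydrogen bond of the ortho phenol for the differentiation; it sets out from 6 and 10 and comes back at 11, so it also passes by steps 5 and 6. Compound 6 is heated with benzyl alcohol 10 in toluene at 110 °C, so that acylketene 14 is captured by the primary alcohol as benzyl 3,5,7-trioxotetradecanoate F6. Et3N in CH2Cl2 and then TFA aromatize it to benzyl 2-heptyl-4,6-dihydroxybenzoate F7. Allyl bromide (1.05 equiv) and K2CO3 in acetone at rt should then etherify only the 4-OH, the 6-OH being held in a hydrogen bond to the ester carbonyl, to give 11.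

**Further compounds**

F1 | step 9 | benzyl 2-heptyl-4,6-dimethoxybenzoate | CCCCCCCc1cc(OC)cc(OC)c1C(=O)OCc1ccccc1
F2 | step 9 | 2-heptyl-4,6-dimethoxybenzoic acid | CCCCCCCc1cc(OC)cc(OC)c1C(=O)O
F3 | step 9 | 2-heptyl-4,6-dimethoxybenzoic trifluoroacetic anhydride | CCCCCCCc1cc(OC)cc(OC)c1C(=O)OC(=O)C(F)(F)F
F4 | step 3 | allyl 4-(2,2-dimethyl-4-oxo-4H-1,3-dioxin-6-yl)-3-oxobutanoate | C=CCOC(=O)CC(=O)CC1=CC(=O)OC(C)(C)O1
F5 | step 3 | allyl 2-[(2,2-dimethyl-4-oxo-4H-1,3-dioxin-6-yl)acetyl]-3-oxodecanoate (enolizable, no defined configuration) | C=CCOC(=O)C(C(=O)CCCCCCC)C(=O)CC1=CC(=O)OC(C)(C)O1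
F6 | step 4 | benzyl 3,5,7-trioxotetradecanoate | CCCCCCCC(=O)CC(=O)CC(=O)CC(=O)OCc1ccccc1
F7 | step 4 | benzyl 2-heptyl-4,6-dihydroxybenzoate | CCCCCCCc1cc(O)cc(O)c1C(=O)OCc1ccccc1
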